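## Structural features

The target 16 is a single tetrahydrofuran ring (O1, C2, C3, C4, C5) with three different carbon substituents on adjacent ring carbons. C2 carries a 3,4,5-trimethoxyphenyl group (ring A) directly, C3 a hydroxymethyl group (C9), and C4 a 3,4,5-trimethoxybenzyl group (C7' and ring B); C5 is a plain ring methylene. C2, C3 and C4 are contiguous stereocentres, (2S,3R,4R): ring A and C9 are trans across C2–C3, and C9 and C7' are cis across C3–C4. The C2–O1 bond is a benzylic ether on an electron-rich arene, so acid can ionise it, which epimerises C2 or lets ring B close onto C2 to an aryltetralin; both arenes are also open to strong oxidants. The cis C3/C4 pair is the less stable arrangement, so any intermediate with a carbonyl group next to C3 or C4 can drift to trans under base. The real difficulty is the absolute and relative control of three adjacent sp3 centres, two of them carrying only carbon substituents, by methods that stay away from acid and base late in the route. The key step uses the 1,3-relationship of the C2 oxygen and C9 through C3: with C2 as a ketone and C9 as an ester, C3 becomes a stereolabile β-keto ester carbon, so one reduction at C2 can fix C2 and C3 together. C4 is next to neither carbonyl group and keeps the configuration it was made with.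

## Logic of the disconnections

16 ⇒ 15. No skeletal bond is cut; the C9–OH group of 16 is traced back to the ester carbonyl of 15. The ester is wanted during the two preceding operations: it withdraws electron density from C2 and so shields the benzylic C2–O1 bond from ionisation, and it leaves the C2 hydroxyl as the only nucleophile able to capture C5. The gain is that C9 needs no protecting group at any stage. The forward step must reduce an ester whose α-carbon C3 has a β-alkoxy group without epimerisation or β-elimination, which calls for a fast, cold hydride reduction.

15 ⇒ 13. The C5–H bond of 15 is exchanged for a C5–OH bond, which gives 13. A lactol is what an aldehyde at C5 and the C2 hydroxyl form on their own, so the ring needs no separate closing step. The forward step must deliver hydride to C5 faster than the Lewis acid can ionise C2–O1 or the cation can lose the C4 proton.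

13 ⇒ 10. The ring bond O1–C5 is cut and the C5 aldehyde is traced to a vinyl group, which adds one carbon in the backward direction and leads to 10. The vinyl group is the most inert aldehyde equivalent available: it survives enolisation at C3, hydride transfer and buffer, and it keeps every carbonyl group away from C4 until C2 and C3 are fixed. The gain is an acyclic compound with one hydroxyl and one ester. The forward step must cleave a terminal alkene beside two electron-rich arenes and a benzylic alcohol.

10 ⇒ 9. The C2–H bond is removed, so C2 becomes a ketone and the C3 stereocentre dissolves into a pair of interconverting epimers. Two of the three stereocentres disappear in one backward operation, and 9 holds only C4. The forward step must pick one face of the ketone and one C3 epimer in the presence of the fixed C4, and must not touch the ester or the alkene.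

9 ⇒ 8 + 4. The C3–C4 bond is cut. C4 is an allylic carbon bearing a stabilised carbon nucleophile, which is the retron of a branched-selective allylic alkylation. The cut divides the molecule into two fragments of similar size, each with one arene, and leaves C4 as the only stereocentre to be set. The forward step must attack the substituted allyl terminus, stop after one alkylation, and take its face selectivity from the ligand.

8 ⇒ 5 + 6. The C3–C9 bond is cut, a Claisen-type acylation of a methyl ketone. Both partners are simple, and the forward step needs only a non-enolisable acyl donor in excess.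

4 ⇒ 3 + 2. The alkene of 4 is cut by cross-metathesis logic. 3 supplies ring B with C7' and one alkene carbon, and 2 supplies the oxygenated allyl terminus. The forward step must give the E alkene and must not move the double bond of 3 into conjugation with its arene.

2 ⇒ 1. The two carbonate C–O bonds are cut, which leaves 1 and a chloroformate; the forward step is a plain double acylation.

## Other disconnections considered

Alternative 1: The cut is the C4–C7' bond, made last on a ring that already holds C2 and C3.
- Forward key step: a diarylprolinol silyl ether would condense with the open aldehyde form of lactol A1, [(2S,3R)-5-hydroxy-2-(3,4,5-trimethoxyphenyl)tetrahydrofuran-3-yl]methyl pivalate, to an enamine. This would add through C4 to quinone methide A3, generated in the flask from 4-(hydroxymethyl)-2,6-dimethoxyphenol A2, to give benzylated lactol A4.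
- In its favour: the step forms a carbon–carbon bond and a stereocentre under catalyst control, it is convergent, and ring B enters late, which is better than the chosen plan if analogues are wanted. Amine-catalysed additions of aldehydes to para-quinone methides are an established reaction type, whereas the chosen key step lies outside demonstrated enzyme scope, so on precedent the alternative is also better.
- Against it here: the quinone methide needs a free para-hydroxyl, so ring B arrives as a phenol that must be methylated afterwards under base. C4 of A4 is α to a masked aldehyde and cis to the C3 substituent, so it can epimerise through the very enamine that formed it. The lactol must open before the catalyst can engage, and the amine can add to A3 instead. A1 already contains C2 and C3, whose control is only moved to an earlier sequence.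
- Comparison: on structure the two plans are equal in their weak point, since both pass through a C5 lactol with the cis C3/C4 pair (A4 and 13). On mechanism the alternative sets C4 last, where it is labile, and the chosen plan sets it first, where it is not. On step economy the end-games are equal (O-methylation, lactol reduction and ester cleavage against steps 6 to 8), but the chosen plan needs no protecting group and reaches 9 in four steps, while A1 is expected to need more.

Alternative 2: The cut is the pair of bonds C3–H and C4–H, with C2 carried through in the wrong configuration and inverted afterwards.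
- Forward key step: hydrogen over Rh/Al2O3 would add syn to the tetrasubstituted C3=C4 bond of dihydrofuran ester A5, methyl (2S)-2-(3,4,5-trimethoxyphenyl)-4-(3,4,5-trimethoxybenzyl)-2,5-dihydrofuran-3-carboxylate, from the face opposite ring A, to give all-cis ester A6. Acid would then epimerise C2 of A6 to the 2,3-trans isomer, which is 15 of the chosen route.
- In its favour: one stereocentre is relayed to two, and syn addition makes the cis C3/C4 relationship a mechanistic necessity. This is better founded than in the chosen plan, where it rests on an enzyme's choice of epimer. A heterogeneous hydrogenation is also operationally simpler than an enzyme screen.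
- Against it here: C2–H of A5 is benzylic, allylic, α to oxygen and vinylogous to the ester, so the only stereocentre of A5 is easily lost by deprotonation, double-bond migration or aromatisation to the furan. A tetrasubstituted alkene needs forcing conditions, under which the benzylic C2–O1 bond can be hydrogenolysed. The epimerisation must open exactly the C2–O1 bond that is the weak point of this skeleton, with ring B placed to close onto the cation, and its result depends on an equilibrium preference. Enantioenriched A5 needs an asymmetric step of its own.
- Comparison: on structure the alternative converges on the same ester 15. On mechanism the chosen plan fixes C2 kinetically and never ionises it, whereas the alternative ionises it on purpose. On step economy the alternative needs two operations after its key step against three, a point where it is better, though this is offset by the unsolved access to A5.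

Alternative 3: The cut is the C3–C9 bond.
- Forward key step: photoexcited decatungstate, (n-Bu4N)4[W10O32], would abstract a hydrogen atom from methanol A8. The hydroxymethyl radical would add to C3 of butenolide A7, (5S)-3-(3,4,5-trimethoxybenzyl)-5-(3,4,5-trimethoxyphenyl)furan-2(5H)-one, anti to ring A, and the reduced catalyst would return a hydrogen atom to C4 to give lactone A9.
- In its favour: C9 enters at its final oxidation level without a protecting group. Anti addition of carbon radicals to γ-substituted butenolides is well founded, so the 2,3-trans relationship is as reliable as in the chosen plan. Only the reduction of the lactone carbonyl to the C5 methylene remains, so in step economy the alternative is better.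
- Against it here: C4 is set by hydrogen-atom return to a planar α-acyl radical that has the new hydroxymethyl group on one face and ring A, one carbon further, on the other. The required cis C3/C4 result therefore has no clear control element, and the cis lactone can epimerise at C4 to the more stable trans isomer. C2–H of A7 and the two benzylic methylene groups are weak C–H bonds that compete with A8 for the excited catalyst. The free hydroxymethyl of A9 can translactonise onto the carbonyl, and during lactone-to-ether reduction it can trap C5 as a bicyclic acetal.
- Comparison: on structure A9 keeps a carbonyl group next to C4 until the end, whereas the chosen plan masks C5 as an alkene while C2 and C3 are set. On mechanism the alternative leaves C4 to an uncontrolled hydrogen-atom transfer, and the chosen plan sets it first with a ligand-controlled step. On step economy the alternative is shorter.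

Key step: step 5

Remark on the chemistry: the (Ra,R,R) ligand named in step 4 is the enantiomer that the accepted facial model of this catalyst family assigns to (S) at C4; should the sense prove opposite, the mirror-image ligand, equally available, is used and nothing else changes.

Remark on the descriptors: the open-chain structures 9 and 10 were checked against 16 and need no correction. C3 and C4 read S in the chain and R in 16 only because substituent priorities change; no centre is inverted after step 5.

## Steps

Step 1
Reactants: 1 (Z)-but-2-ene-1,4-diol
Product: 2 (Z)-but-2-ene-1,4-diyl dimethyl dicarbonate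
Conditions: ClCO2Me (2.5 equiv), pyridine (3 equiv), CH2Cl2, 0 °C to rt
Reagents that add atoms: methyl chloroformate, COC(=O)Cl
Why: Acylation of both primary allylic hydroxyls to the bis(methyl carbonate), with pyridine taking up the HCl; the alkene geometry is irrelevant because metathesis erases it.

Step 2
Reactants: 3 5-allyl-1,2,3-trimethoxybenzene; 2 (Z)-but-2-ene-1,4-diyl dimethyl dicarbonate
Product: 4 methyl (E)-4-(3,4,5-trimethoxyphenyl)but-2-en-1-yl carbonate
Conditions: second-generation Hoveyda–Grubbs catalyst RuCl2(H2IMes)(=CH-C6H4-2-O-i-Pr) (2.5 mol %), 2 (3 equiv), 1,4-benzoquinone (10 mol %), CH2Cl2, 40 °C; chromatography on AgNO3-impregnated silica if Z isomer remains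
Reagents that add atoms: none
Why: Olefin cross-metathesis of a terminal allylarene with an excess of a symmetrical internal olefin exchanges the CH2 terminus of 3 for one half of 2, and reversibility should leave mainly the E alkene. Benzoquinone is added to suppress migration of the double bond of 3 into conjugation with ring B.

Step 3
Reactants: 5 3',4',5'-trimethoxyacetophenone; 6 dimethyl carbonate
Product: 8 methyl 3-oxo-3-(3,4,5-trimethoxyphenyl)propanoate, via sodium enolate 7 (not isolated)
Conditions: NaH (2.5 equiv), 6 (3 equiv), toluene, 110 °C; then 1 M HCl
Reagents that add atoms: none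
Why: Claisen-type carbomethoxylation of the methyl ketone enolate by the non-enolisable carbonate forms the C3–C9 bond; deprotonation of the product to enolate 7 drives the equilibrium and acid releases 8.

Step 4
Reactants: 8 methyl 3-oxo-3-(3,4,5-trimethoxyphenyl)propanoate; 4 methyl (E)-4-(3,4,5-trimethoxyphenyl)but-2-en-1-yl carbonate
Product: 9 methyl 3-oxo-3-(3,4,5-trimethoxyphenyl)-2-[(2S)-1-(3,4,5-trimethoxyphenyl)but-3-en-2-yl]propanoate (C4 is S; both epimers at C3)
Conditions: [Ir(cod)Cl]2 (2 mol %), (Ra)-1,1'-binaphthyl-2,2'-diyl N,N-bis[(R)-1-phenylethyl]phosphoramidite (4 mol %), 1,5,7-triazabicyclo[4.4.0]dec-5-ene (8 mol %), THF, rt; 8 (1.5 equiv)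
Reagents that add atoms: none
Why: Iridium-catalysed asymmetric allylic alkylation: the cyclometalated iridium–phosphoramidite complex ionises the linear carbonate to an allyl complex, and the enolate of 8, formed by the released methoxide, attacks the substituted allyl terminus, so the C3–C4 bond forms at the branched position. The ligand decides the face of attack and sets C4 as S; C3 forms as both epimers, which is of no consequence because they interconvert.

Step 5
Reactants: 9 methyl 3-oxo-3-(3,4,5-trimethoxyphenyl)-2-[(2S)-1-(3,4,5-trimethoxyphenyl)but-3-en-2-yl]propanoate
Product: 10 methyl (2S,3S)-3-hydroxy-3-(3,4,5-trimethoxyphenyl)-2-[(2S)-1-(3,4,5-trimethoxyphenyl)but-3-en-2-yl]propanoate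
Conditions: ketoreductase (hit from a screened panel), NADP+ (cat.), glucose dehydrogenase, D-glucose (1.5 equiv), KH2PO4/K2HPO4 buffer (0.1 M, pH 7.5), DMSO (15 vol %), 30 °C
Reagents that add atoms: none
Why: Proposed new method: in buffer at pH 7.5 the C3 epimers of 9 interconvert through the enol, because C3–H lies between the aryl ketone and the ester, while the ketoreductase should bind only one epimer productively and pass the hydride of NADPH to one face of the C2 carbonyl, the cofactor being recycled by glucose dehydrogenase and glucose. The closest known reaction type is the ketoreductase-catalysed dynamic reductive kinetic resolution of α-alkyl and α-amido β-keto esters, aryl ketones included; an α-substituent that is a branched carbon bearing a stereocentre and a second bulky arene has not been shown, so the enzyme has to be found by screening a panel and, if need be, by engineering the hit. The step closes no ring and makes no skeletal bond; only the C2–H bond is formed. C2 is set as S by the active site, which fixes the face of hydride delivery, and C3 is set as S by the enzyme's choice of epimer, which places the C2 hydroxyl and the C4-bearing chain syn when C9–C3–C2–ring A is drawn as a zigzag. The step needs face selectivity at C2, epimer selectivity at C3, epimerisation faster than reduction of the unwanted epimer, and reduction of the ketone alone; the last is inherent in nicotinamide hydride transfer, which touches neither ester nor alkene, and the acidity of C3–H secures the third. C4 is not α to a carbonyl group and cannot epimerise, so it stays S and turns every stereochemical error of the enzyme into a separable diastereomer in place of an enantiomer. An isolated enzyme preparation is preferred to whole cells so that esterases do not hydrolyse the methyl ester, which would be followed by decarboxylation.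

Step 6
Reactants: 10 methyl (2S,3S)-3-hydroxy-3-(3,4,5-trimethoxyphenyl)-2-[(2S)-1-(3,4,5-trimethoxyphenyl)but-3-en-2-yl]propanoate
Product: 13 methyl (2S,3S,4R)-5-hydroxy-2-(3,4,5-trimethoxyphenyl)-4-(3,4,5-trimethoxybenzyl)tetrahydrofuran-3-carboxylate (both anomers), via triol 11 (not isolated), via hydroxy aldehyde 12 (not isolated)
Conditions: OsO4 (2 mol %), NaIO4 (4 equiv), 2,6-lutidine (2 equiv), 1,4-dioxane/H2O 3:1, rt
Reagents that add atoms: osmium tetroxide, O=[Os](=O)(=O)=O (donates the C5 oxygen, catalytic); sodium periodate, [Na+].[O-]I(=O)(=O)=O (restores the oxo ligands of osmium)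
Why: Lemieux–Johnson oxidative cleavage: catalytic osmylation gives triol 11, periodate cleaves its glycol to aldehyde 12, and the C2 hydroxyl adds to the aldehyde to close the five-membered lactol through the O1–C5 bond. Osmium/periodate is chosen over ozone because it leaves the two electron-rich arenes alone, and the near-neutral medium with immediate lactol formation should keep C4, now next to a masked aldehyde, from epimerising.

Step 7
Reactants: 13 methyl (2S,3S,4R)-5-hydroxy-2-(3,4,5-trimethoxyphenyl)-4-(3,4,5-trimethoxybenzyl)tetrahydrofuran-3-carboxylate
Product: 15 methyl (2S,3S,4R)-2-(3,4,5-trimethoxyphenyl)-4-(3,4,5-trimethoxybenzyl)tetrahydrofuran-3-carboxylate, via oxocarbenium ion 14 (not isolated)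
Conditions: Et3SiH (3 equiv), BF3·OEt2 (1.2 equiv), CH2Cl2, −78 °C
Reagents that add atoms: none
Why: Ionic hydrogenation of a lactol: BF3·OEt2 ionises the C5 hydroxyl to oxocarbenium ion 14 and Et3SiH delivers hydride to C5, which is no stereocentre in the product. The ester at C3 disfavours ionisation of the benzylic C2–O1 bond, so C2, C3 and C4 should pass unchanged at −78 °C.

Step 8
Reactants: 15 methyl (2S,3S,4R)-2-(3,4,5-trimethoxyphenyl)-4-(3,4,5-trimethoxybenzyl)tetrahydrofuran-3-carboxylate
Product: 16 [(2S,3R,4R)-2-(3,4,5-trimethoxyphenyl)-4-(3,4,5-trimethoxybenzyl)tetrahydrofuran-3-yl]methanol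
Conditions: LiAlH4 (1.5 equiv), THF, 0 °C; then H2O, aq NaOH
Reagents that add atoms: none
Why: Hydride reduction of the methyl ester to the primary alcohol C9; addition to the ester carbonyl should be far faster than deprotonation at C3, so neither epimerisation at C3 nor β-elimination of O1 is expected. The C3 descriptor changes from S to R by priority only.

## Compound list

1 | (Z)-but-2-ene-1,4-diol | OC/C=C\CO | starting material
2 | (Z)-but-2-ene-1,4-diyl dimethyl dicarbonate | COC(=O)OC/C=C\COC(=O)OC | intermediate
3 | 5-allyl-1,2,3-trimethoxybenzene | C=CCc1cc(OC)c(OC)c(OC)c1 | starting material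
4 | methyl (E)-4-(3,4,5-trimethoxyphenyl)but-2-en-1-yl carbonate | COC(=O)OC/C=C/Cc1cc(OC)c(OC)c(OC)c1 | intermediate
5 | 3',4',5'-trimethoxyacetophenone | CC(=O)c1cc(OC)c(OC)c(OC)c1 | starting material
6 | dimethyl carbonate | COC(=O)OC | starting material
7 | sodium (Z)-3-methoxy-3-oxo-1-(3,4,5-trimethoxyphenyl)prop-1-en-1-olate | [Na+].[O-]/C(=C\C(=O)OC)c1cc(OC)c(OC)c(OC)c1 | intermediate (not isolated)
8 | methyl 3-oxo-3-(3,4,5-trimethoxyphenyl)propanoate | COC(=O)CC(=O)c1cc(OC)c(OC)c(OC)c1 | intermediate
9 | methyl 3-oxo-3-(3,4,5-trimethoxyphenyl)-2-[(2S)-1-(3,4,5-trimethoxyphenyl)but-3-en-2-yl]propanoate, both C3 epimers | COc1cc(C[C@@H](C=C)C(C(=O)OC)C(=O)c2cc(OC)c(OC)c(OC)c2)cc(OC)c1OC | intermediate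
10 | methyl (2S,3S)-3-hydroxy-3-(3,4,5-trimethoxyphenyl)-2-[(2S)-1-(3,4,5-trimethoxyphenyl)but-3-en-2-yl]propanoate | COc1cc(C[C@@H](C=C)[C@H](C(=O)OC)[C@H](O)c2cc(OC)c(OC)c(OC)c2)cc(OC)c1OC | intermediate
11 | methyl (2S,3S)-2-[(2R)-3,4-dihydroxy-1-(3,4,5-trimethoxyphenyl)butan-2-yl]-3-hydroxy-3-(3,4,5-trimethoxyphenyl)propanoate, both epimers at the new secondary carbinol | COc1cc(C[C@@H](C(O)CO)[C@H](C(=O)OC)[C@H](O)c2cc(OC)c(OC)c(OC)c2)cc(OC)c1OC | intermediate (not isolated)
12 | methyl (2S,3S)-3-hydroxy-2-[(2R)-1-oxo-3-(3,4,5-trimethoxyphenyl)propan-2-yl]-3-(3,4,5-trimethoxyphenyl)propanoate | COc1cc(C[C@@H](C=O)[C@H](C(=O)OC)[C@H](O)c2cc(OC)c(OC)c(OC)c2)cc(OC)c1OC | intermediate (not isolated)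
13 | methyl (2S,3S,4R)-5-hydroxy-2-(3,4,5-trimethoxyphenyl)-4-(3,4,5-trimethoxybenzyl)tetrahydrofuran-3-carboxylate, both anomers | COc1cc(C[C@H]2C(O)O[C@H](c3cc(OC)c(OC)c(OC)c3)[C@H]2C(=O)OC)cc(OC)c1OC | intermediate
14 | (2S,3S,4R)-3-(methoxycarbonyl)-2-(3,4,5-trimethoxyphenyl)-4-(3,4,5-trimethoxybenzyl)-3,4-dihydro-2H-furan-1-ium | COc1cc(C[C@H]2C=[O+][C@H](c3cc(OC)c(OC)c(OC)c3)[C@H]2C(=O)OC)cc(OC)c1OC | intermediate (not isolated)
15 | methyl (2S,3S,4R)-2-(3,4,5-trimethoxyphenyl)-4-(3,4,5-trimethoxybenzyl)tetrahydrofuran-3-carboxylate | COc1cc(C[C@H]2CO[C@H](c3cc(OC)c(OC)c(OC)c3)[C@H]2C(=O)OC)cc(OC)c1OC | intermediate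
16 | [(2S,3R,4R)-2-(3,4,5-trimethoxyphenyl)-4-(3,4,5-trimethoxybenzyl)tetrahydrofuran-3-yl]methanol (CNP0321241.1) | COc1cc(C[C@H]2CO[C@H](c3cc(OC)c(OC)c(OC)c3)[C@H]2CO)cc(OC)c1OC | target

## Step count and least certain steps

Total step count: 8. Longest linear sequence: 7 steps (steps 1, 2, 4, 5, 6, 7 and 8, from 1 to 16); step 3 lies on the side branch that supplies 8.

Step 5 (key step, proposed new method). The most likely failure is that no enzyme of the panel turns over so hindered a ketone, or that reduction of the unwanted C3 epimer keeps pace with epimerisation, so that a mixture of diastereomers forms. The cause is the branched α-substituent with a second bulky arene, which may not fit any active site and also slows enolisation. Fallback with known chemistry, setting out from 9 and returning at 10: chelation-controlled reduction of 9 with Zn(BH4)2 in Et2O at −20 °C, a syn-selective reduction of α-substituted β-keto esters in which each C3 epimer gives its own syn alcohol. The two syn products are diastereomers because of the fixed C4 and are separated by chromatography: 10 and methyl (2R,3R)-3-hydroxy-3-(3,4,5-trimethoxyphenyl)-2-[(2S)-1-(3,4,5-trimethoxyphenyl)but-3-en-2-yl]propanoate F1. F1 is oxidised back to 9 with Dess–Martin periodinane and recycled. The price is separation and recycling in place of a dynamic process.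

Step 4. The most likely failures are attack at the unsubstituted allyl terminus, a second allylation at C3, low face selectivity with a bulky aroylacetate, or loss of a proton from the allyl intermediate to a 1-arylbutadiene. The nucleophile is larger than those for which this catalyst family is best documented. Fallback, setting out from 4 and returning at 9: the same iridium catalyst with dimethyl malonate, the best documented nucleophile for alkyl-substituted allyl carbonates, should give dimethyl 2-[(2S)-1-(3,4,5-trimethoxyphenyl)but-3-en-2-yl]propanedioate F2. Dealkoxycarbonylation (LiCl, wet DMSO, 150 °C) gives methyl (3R)-3-(3,4,5-trimethoxybenzyl)pent-4-enoate F3, whose stereocentre is β to the ester and cannot epimerise. Deprotonation of F3 with LiN(i-Pr)2 (2.2 equiv, THF, −78 °C) and C-acylation with 3,4,5-trimethoxybenzoyl chloride gives 9. The C2–C3 bond is thus made after the C3–C4 bond, at the cost of two steps.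

Step 7. The most likely failure is ionisation of the benzylic C2–O1 bond by the Lewis acid, leading to epimerisation at C2, reductive ring opening or closure of ring B onto C2. A second risk is proton loss from C4 of cation 14 to an enol ether, followed by return of the proton from the other face. Both arise because a cationic pathway is run on an acid-sensitive skeleton. Fallback, setting out from 13 and returning at 15, through a C5 radical in place of a cation: neutral thioacetalisation of 13 with PhSSPh and n-Bu3P in THF should give methyl (2S,3S,4R)-5-(phenylsulfanyl)-2-(3,4,5-trimethoxyphenyl)-4-(3,4,5-trimethoxybenzyl)tetrahydrofuran-3-carboxylate F4. Homolysis of the C5–S bond with n-Bu3SnH and azobisisobutyronitrile in toluene at 80 °C then gives 15; the α-oxygen radical at C5 takes up hydrogen without touching C2 or C4.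

Step 2. The most likely failures are formation of an E/Z mixture and migration of the double bond of 3 towards ring B under ruthenium hydride catalysis. A Z contaminant would react through a different allyl geometry in step 4 and lower the enantiomeric purity at C4. Fallback, setting out from 3 and returning at 4, which also makes step 1 unnecessary: cross-metathesis of 3 with methyl acrylate (same catalyst, CH2Cl2, 40 °C) is strongly E-selective and should give methyl (E)-4-(3,4,5-trimethoxyphenyl)but-2-enoate F5. Reduction with i-Bu2AlH (CH2Cl2, −78 °C) gives (E)-4-(3,4,5-trimethoxyphenyl)but-2-en-1-ol F6, and ClCO2Me/pyridine gives 4. F5 must be kept neutral and cold, because its methylene group is doubly activated.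

## Further compounds

F1 | step 5 | methyl (2R,3R)-3-hydroxy-3-(3,4,5-trimethoxyphenyl)-2-[(2S)-1-(3,4,5-trimethoxyphenyl)but-3-en-2-yl]propanoate | COc1cc(C[C@@H](C=C)[C@@H](C(=O)OC)[C@@H](O)c2cc(OC)c(OC)c(OC)c2)cc(OC)c1OC
F2 | step 4 | dimethyl 2-[(2S)-1-(3,4,5-trimethoxyphenyl)but-3-en-2-yl]propanedioate | COc1cc(C[C@@H](C=C)C(C(=O)OC)C(=O)OC)cc(OC)c1OC
F3 | step 4 | methyl (3R)-3-(3,4,5-trimethoxybenzyl)pent-4-enoate | COc1cc(C[C@@H](C=C)CC(=O)OC)cc(OC)c1OC
F4 | step 7 | methyl (2S,3S,4R)-5-(phenylsulfanyl)-2-(3,4,5-trimethoxyphenyl)-4-(3,4,5-trimethoxybenzyl)tetrahydrofuran-3-carboxylate, both anomers | COc1cc(C[C@H]2C(Sc3ccccc3)O[C@H](c4cc(OC)c(OC)c(OC)c4)[C@H]2C(=O)OC)cc(OC)c1OC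
F5 | step 2 | methyl (E)-4-(3,4,5-trimethoxyphenyl)but-2-enoate | COC(=O)/C=C/Cc1cc(OC)c(OC)c(OC)c1
F6 | step 2 | (E)-4-(3,4,5-trimethoxyphenyl)but-2-en-1-ol | OC/C=C/Cc1cc(OC)c(OC)c(OC)c1
A1 | alternative 1 | [(2S,3R)-5-hydroxy-2-(3,4,5-trimethoxyphenyl)tetrahydrofuran-3-yl]methyl pivalate, both anomers | C1C(O)O[C@H](c2cc(OC)c(OC)c(OC)c2)[C@H]1COC(=O)C(C)(C)C
A2 | alternative 1 | 4-(hydroxymethyl)-2,6-dimethoxyphenol | COc1cc(CO)cc(OC)c1O
A3 | alternative 1 | 2,6-dimethoxy-4-methylidenecyclohexa-2,5-dien-1-one | C=C1C=C(OC)C(=O)C(OC)=C1
A4 | alternative 1 | [(2S,3R,4R)-5-hydroxy-4-(4-hydroxy-3,5-dimethoxybenzyl)-2-(3,4,5-trimethoxyphenyl)tetrahydrofuran-3-yl]methyl pivalate, 5R anomer drawn | COc1cc(C[C@H]2[C@H](O)O[C@H](c3cc(OC)c(OC)c(OC)c3)[C@H]2COC(=O)C(C)(C)C)cc(OC)c1O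
A5 | alternative 2 | methyl (2S)-2-(3,4,5-trimethoxyphenyl)-4-(3,4,5-trimethoxybenzyl)-2,5-dihydrofuran-3-carboxylate | COc1cc(CC2=C(C(=O)OC)[C@H](c3cc(OC)c(OC)c(OC)c3)OC2)cc(OC)c1OC
A6 | alternative 2 | methyl (2R,3S,4R)-2-(3,4,5-trimethoxyphenyl)-4-(3,4,5-trimethoxybenzyl)tetrahydrofuran-3-carboxylate, all-cis | COc1cc(C[C@H]2CO[C@@H](c3cc(OC)c(OC)c(OC)c3)[C@H]2C(=O)OC)cc(OC)c1OC
A7 | alternative 3 | (5S)-3-(3,4,5-trimethoxybenzyl)-5-(3,4,5-trimethoxyphenyl)furan-2(5H)-one | COc1cc(CC2=C[C@@H](c3cc(OC)c(OC)c(OC)c3)OC2=O)cc(OC)c1OC
A8 | alternative 3 | methanol | CO
A9 | alternative 3 | (3R,4R,5S)-4-(hydroxymethyl)-3-(3,4,5-trimethoxybenzyl)-5-(3,4,5-trimethoxyphenyl)dihydrofuran-2(3H)-one | COc1cc(C[C@H]2C(=O)O[C@H](c3cc(OC)c(OC)c(OC)c3)[C@H]2CO)cc(OC)c1OC
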